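A small charge of incoming ligand, 0.800 equivalents on the starting complex and so the limiting reagent, went into the noon and winter runs, and this is the note I left for whoever took over the bench.

the same everywhere: starting complex 0.17 M
- noon: incoming ligand 0.136 M; leaving ligand 0.57 M; run made earlier
- winter: incoming ligand 0.136 M; leaving ligand 1.7 M; run made earlier
- delta: incoming ligand 0.136 M; leaving ligand 0.850 M; time 2.0 min
- theta: incoming ligand 0.340 M; leaving ligand 0.850 M; time 2.0 min
- alpha: incoming ligand 0.680 M; leaving ligand 0.850 M; time 2.0 min

- noon (time / s: complex with three exchanged / %, complex with one exchanged / %): 10.0: 3.5, 13.8; 15.0: 3.7, 11.2; 20.0: 4.6, 9.5; 30.0: 4.7, 8.0; 40.0: 4.6, 6.4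
- winter (time / s: complex with three exchanged / %, complex with one exchanged / %): 10.0: 2.5, 8.6; 15.0: 2.5, 7.7; 25.0: 2.5, 6.0; 30.0: 2.5, 5.7; 40.0: 2.4, 5.3

(each reading ± 0.3 percentage points)

- complex with three exchanged at the end, in percent of the starting complex charged, for each flask in turn (delta, theta, alpha)

- no earlier run changes the charge of incoming ligand; that part of a forecast is a guess

I could read two complexes, so I counted the ligand they held, one in each complex with one exchanged and 3 in each complex with three exchanged, and divided by the ligand charged. At the last reading, 40.0 s, this fraction was 25.2% at noon and 15.6% in winter. Their geometric mean, 19.9%, I called the seen share and took, as a rough reading with the scatter of the runs in it, for the flasks at 0.850 M of leaving ligand. That put 80.1% of the charge out of sight, free or in unread forms, and I asked my successor not to book it to any one form, since no reading named one.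

For delta, the complex with three exchanged read 4.6% at noon and 2.4% in winter at that last reading, and I expected a value between them. For theta and alpha I borrowed the share, which was a guess, since no run had changed the charge and the readings stopped at 40.0 s, earlier than 2.0 min. Letting the complex with three exchanged carry the seen ligand gave 13.2% and 26.5%.

The forecast said 3.7%, 23% and 70%, higher than mine for theta and alpha, and of alpha it said “That last figure is largely a guess”.

The flasks gave 1.82%, 9.20% and 27.4% for delta, theta and alpha.

    complex with two exchanged + incoming ligand ⇌ leaving ligand + complex with three exchanged (K = 21.0, k = 3.30 L mol⁻¹ s⁻¹)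
    starting complex + incoming ligand ⇌ leaving ligand + complex with one exchanged (K = 3.40, k = 1.10 L mol⁻¹ s⁻¹)
    complex with one exchanged + incoming ligand ⇌ leaving ligand + complex with two exchanged (K = 33.0, k = 0.730 L mol⁻¹ s⁻¹)
    complex with one exchanged + incoming ligand → over-reaction product (k = 1.00 L mol⁻¹ s⁻¹)

Among the unread forms, over-reaction product stood at 61.3% of the starting complex charged in theta at 2.00 min. Counted as before, the seen share at that time was 15.2% in theta, lower than the 19.9% I had carried, and 20.6% in alpha, with 43% of its incoming ligand still left.

All runs come from a simulation with constants of no real substance.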